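Remark: neolignan numbering is used (C7 = carbinol carbon on ring A, C8 = carbon bearing the ether oxygen, C9 = methyl carbon; ring A = 3-hydroxy-4,5-dimethoxyphenyl, ring B = 4-allyl-2,6-dimethoxyphenyl). Compounds 1, 2, 4 and 7 are assumed to be purchasable.

## Analysis of the target

The target is an acyclic 8-O-4' neolignan. Its C7–C8–C9 chain carries ring A and a hydroxyl on C7, and on C8 the methyl group C9 and an ether oxygen to C4' of ring B; the two arenes are the only rings. The only stereocentres are C7 and C8, both R and adjacent. They are threo: hydroxyl and aryloxy lie on opposite sides in the Fischer projection and syn in the zigzag drawing of the chain. Three groups limit the chemistry: the free phenol on ring A, the C7 alcohol, which is benzylic on a ring with a para-methoxy group and so ionises and epimerises under acid, and the terminal allyl group on ring B, which excludes hydrogenolysis, hydroboration and isomerising conditions. The ether oxygen on C8 sits between two ortho-methoxy groups, so forming the C8–O bond at a secondary stereocentre, by substitution or by metal-catalysed coupling, would have to compete with elimination. The difficulty is therefore to set two contiguous acyclic stereocentres in relative and absolute sense while attaching this crowded aryloxy group to one of them. The plan rests on the vicinal O,O pair at C7 and C8 with C9 read as a reduced carboxyl carbon: C7–C8 is then the bond of a syn-selective aryloxyacetate aldol addition to the ring A aldehyde, and the ether oxygen can be attached beforehand at a CH2 group.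

## Retrosynthetic reasoning

15 ⇒ 14. The last bond cut is the O–Si bond of a silyl ether on the ring A phenol. The phenol must be masked throughout because it would consume the boron reagent and the sulfonylating agent. A bulky trialkylsilyl ether is chosen because it leaves with fluoride ion, which touches neither the allyl group nor the acid-sensitive C7 alcohol.

14 ⇒ 13 ⇒ 12. C9 is written back as an oxygenated carbon. The methyl group of 14 comes from the primary sulfonate 13 by hydride displacement, and 13 comes from the 1,3-diol 12 by sulfonylation of the primary hydroxyl. This costs two functional-group steps but is what opens the aldol disconnection. The forward reactions must distinguish the primary C9 hydroxyl from the hindered benzylic C7 hydroxyl, and must deliver hydride faster than the C7 alkoxide can attack C9.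

12 ⇒ 11. The diol is the reduction product of the N-acyl oxazolidinone 11, in which C9 is the imide carbonyl. Reductive cleavage returns the auxiliary 4 and must not cause retro-aldol cleavage of the C7–C8 bond.

11 ⇒ 6 + 8. The C7–C8 bond is cut. It is the only bond whose cleavage removes both stereocentres at once, and it divides the molecule into two fragments of similar size, each one or two steps from a purchasable arene. Cutting C8–O instead would require substitution at a secondary stereocentre by a di-ortho-substituted phenol oxygen. Cutting the bond from C7 to ring A would leave a configurationally fragile α-aryloxy aldehyde. In the forward direction the boron enolate 9 of imide 6 must add to aldehyde 8 with syn selectivity and with the facial sense set by the auxiliary. Aldehyde 8 has no α-hydrogen, so only one partner can enolise.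

6 ⇒ 3 + 4, and 3 ⇒ 1 + 2. The imide N–C(O) bond is cut to give acid 3 and oxazolidinone 4. The ether bond between the ring B oxygen and the CH2 group is cut to give phenol 1 and bromoacetic acid 2. The hindered C–O bond is thus made by displacement at an unhindered primary carbon before any stereocentre exists.

8 ⇒ 7. The silyl ether of the aldehyde is cut back to the purchasable hydroxy aldehyde 7; only a phenol silylation is needed.

## Alternatives that were turned down

Alternative 1: The C7–O and C8–H bonds are disconnected together, back to the (E)-aryl enol ether A1, in which ring B carries bromine in place of the allyl group and the ring A phenol is silylated. In the forward key step one enantiomer of monoisopinocampheylborane would add boron to C7 and hydrogen to C8 across one face of A1, and alkaline H2O2 would turn C7–B into C7–OH with retention to give the threo alcohol A2.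
- For: syn addition to the E alkene translates alkene geometry directly into the threo relationship, and the oxygen on C8 reinforces the regiochemistry. C9 is a methyl group from the start, and no auxiliary is attached or removed. After the stereo-defining event this alternative is shorter than the chosen route.
- Against: the organoborane has boron on C7 and an aryloxy leaving group on C8, an arrangement set up for β-elimination; the alkene so formed would be hydroborated again without control. Facial discrimination by the chiral borane on a trisubstituted, heteroatom-substituted alkene is uncertain. A1 must be geometrically pure, and a stereoselective synthesis of an enol ether of a 2,6-dimethoxyphenol is itself not trivial. A borane would also attack an allyl group, so A2 carries bromine and needs a late cross-coupling allylation beside a free benzylic alcohol.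
- Comparison: the chosen route offers relative and absolute control from a closed transition state and a covalently bound auxiliary, minor isomers that are diastereomers and can be separated, and an allyl group carried through untouched.

Alternative 2: The bond between the C8 oxygen and C4' of ring B is cut. The forward key step is a C–O coupling with Pd2(dba)3, t-BuBrettPhos and Cs2CO3 between the free C8 hydroxyl of the monosilylated (1R,2R)-diol A3 and the ring B aryl bromide A4, giving the bis-silyl ether A5. A3 would first have to come from an asymmetric dihydroxylation and a regioselective monosilylation.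
- For: both stereocentres come from a catalytic, highly predictable dihydroxylation, and C9 is a methyl group throughout. On catalyst economy and confidence in enantioselectivity this alternative is stronger than an auxiliary aldol.
- Against: A4 is electron-rich and di-ortho-substituted and the alcohol is secondary, the least favourable combination for this coupling. Reductive elimination of the C–O bond is slow, and β-hydride elimination from the palladium alkoxide, which oxidises C8 and reduces the arene, competes. Zerovalent palladium with base at elevated temperature can also move the allyl double bond into conjugation. A3 requires silylation of the C7 hydroxyl in preference to the similarly hindered C8 hydroxyl, and two silyl groups must be removed at the end.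
- Comparison: the chosen route forms the same ether bond by a Williamson reaction at a CH2 group, so its risk lies in a well-understood C–C bond formation and not in a worst-case C–O coupling.

Alternative 3: The bond from C7 to C1 of ring A is cut. The forward key step adds the ring A arylmagnesium bromide A7 to the magnesium chelate of (R)-2-(4-allyl-2,6-dimethoxyphenoxy)propanal A6. It forms the C7 stereocentre under chelation control and gives the silyl ether A8, which is the same compound as 14.
- For: C8 comes from the chiral pool, C9 is already a methyl group, and A8 is reached without auxiliary or C9 redox steps. In step count this is the shortest of all the strategies and clearly shorter than the chosen one.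
- Against: the threo outcome depends on magnesium binding an aryl alkyl ether oxygen whose lone pairs are delocalised into ring B and which is flanked by two methoxy groups. Weak chelation lets the Felkin–Anh pathway to the erythro isomer compete. A6 has an acidic α-hydrogen next to an aryloxy group and can racemise during its preparation or under the basic organomagnesium reagent. The ether in A6 would have to be made by an inverting substitution at a secondary carbon with the crowded phenol 1.
- Comparison: the chosen route pays three extra steps after the C–C bond formation, but sets both stereocentres in one closed transition state and never forms the hindered ether at a stereocentre.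

Key step: step 4

## Route

Step 1
Reactants: 1 4-allyl-2,6-dimethoxyphenol (methoxyeugenol); 2 bromoacetic acid
Product: 3 (4-allyl-2,6-dimethoxyphenoxy)acetic acid
Conditions: NaH (2.5 equiv), THF/DMF, 0 °C to rt; then aq. HCl
Reagents that add atoms: none
Why: Williamson ether synthesis: NaH converts 2 into its carboxylate and 1 into the phenoxide, which displaces bromide at an unhindered primary carbon (SN2); the crowded phenol oxygen is thus alkylated at CH2 and not at a stereocentre, and NaH at room temperature should not move the allyl double bond into conjugation.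

Step 2
Reactants: 3 (4-allyl-2,6-dimethoxyphenoxy)acetic acid; 4 (S)-4-benzyloxazolidin-2-one
Product: 6 (S)-4-benzyl-3-[(4-allyl-2,6-dimethoxyphenoxy)acetyl]oxazolidin-2-one, via mixed pivalic anhydride 5 (not isolated)
Conditions: t-BuCOCl, Et3N, THF, −20 °C; then LiCl, 4, −20 °C to rt
Reagents that add atoms: none
Why: N-acylation of an oxazolidinone through a mixed anhydride: the pivaloyl carbonyl of 5 is shielded by the tert-butyl group, so the LiCl-activated oxazolidinone attacks the aryloxyacetyl carbonyl; no stereocentre is at risk.

Step 3
Reactants: 7 3-hydroxy-4,5-dimethoxybenzaldehyde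
Product: 8 4,5-dimethoxy-3-(triisopropylsilyloxy)benzaldehyde
Conditions: i-Pr3SiCl, imidazole, DMF, rt
Reagents that add atoms: triisopropylsilyl chloride, CC(C)[Si](Cl)(C(C)C)C(C)C
Why: Silylation of a phenol with a trialkylsilyl chloride and imidazole; the triisopropylsilyl ether should survive the boron triflate, LiBH4, sulfonylation and LiBHEt3 and leave with fluoride at the end.

Step 4
Reactants: 6 (S)-4-benzyl-3-[(4-allyl-2,6-dimethoxyphenoxy)acetyl]oxazolidin-2-one; 8 4,5-dimethoxy-3-(triisopropylsilyloxy)benzaldehyde
Product: 11 (S)-4-benzyl-3-[(2S,3R)-2-(4-allyl-2,6-dimethoxyphenoxy)-3-hydroxy-3-[3,4-dimethoxy-5-(triisopropylsilyloxy)phenyl]propanoyl]oxazolidin-2-one, via Z-configured dibutylboron enolate 9 (not isolated), via dibutylboron aldolate 10 (not isolated)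
Conditions: Bu2BOTf (1.1 equiv), i-Pr2NEt, CH2Cl2, −78 °C then 0 °C; 8, −78 °C to 0 °C; pH 7 buffer, MeOH, 30% H2O2, 0 °C
Reagents that add atoms: none
Why: Bu2BOTf activates the imide carbonyl and i-Pr2NEt removes a C8 proton to give the Z-configured boron enolate 9, in which the aryloxy group is cis to the O–B bond because the other geometry would clash with the auxiliary (allylic strain). Boron then binds the aldehyde oxygen of 8; having no further free site it releases the oxazolidinone carbonyl, and the C7–C8 bond forms through a closed six-membered chair (Zimmerman–Traxler) transition state that ends in the boron aldolate 10. The closest known reaction type is the Evans syn-aldol of N-glycolyl (alkoxyacetyl and aryloxyacetyl) oxazolidinones with aromatic aldehydes. No ring is closed; one skeletal bond and two stereocentres are formed. The relative configuration follows from the Z enolate combined with the chair in which the ring A aryl group of 8 is equatorial, which places the C7 oxygen and the C8 aryloxy group syn. The absolute configuration follows from the (S)-benzyl auxiliary, which in the reacting conformer turns its carbonyl dipole away from the enolate oxygen and shields one enolate face with the benzyl group, so the (2S,3R) imide should result (7R,8R in the target, the C8 descriptor changing only because C9 later loses priority). The step needs syn over anti and one syn adduct over the other: only a slight excess of boron triflate keeps the pathway closed, 8 has no α-hydrogen and cannot enolise, and the allyl group and the aryl silyl ether are inert to the boron reagent. Buffered H2O2 oxidises the B–C bonds of 10 and frees 11 without epoxidising the unactivated alkene.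

Step 5
Reactants: 11 (S)-4-benzyl-3-[(2S,3R)-2-(4-allyl-2,6-dimethoxyphenoxy)-3-hydroxy-3-[3,4-dimethoxy-5-(triisopropylsilyloxy)phenyl]propanoyl]oxazolidin-2-one
Product: 12 (1R,2R)-2-(4-allyl-2,6-dimethoxyphenoxy)-1-[3,4-dimethoxy-5-(triisopropylsilyloxy)phenyl]propane-1,3-diol
Conditions: LiBH4, MeOH (1 equiv), THF, 0 °C
Reagents that add atoms: none
Why: Reductive cleavage of an N-acyl oxazolidinone: LiBH4 attacks the exocyclic imide carbonyl, helped by lithium chelation to the free C7 hydroxyl, and reduces it through the aldehyde to the primary alcohol while auxiliary 4 is released; no bond to C7 or C8 is broken, and the alkene and the silyl ether are inert to borohydride.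

Step 6
Reactants: 12 (1R,2R)-2-(4-allyl-2,6-dimethoxyphenoxy)-1-[3,4-dimethoxy-5-(triisopropylsilyloxy)phenyl]propane-1,3-diol
Product: 13 (2R,3R)-2-(4-allyl-2,6-dimethoxyphenoxy)-3-hydroxy-3-[3,4-dimethoxy-5-(triisopropylsilyloxy)phenyl]propyl 4-methylbenzenesulfonate
Conditions: TsCl (1.1 equiv), pyridine, CH2Cl2, 0 °C
Reagents that add atoms: 4-methylbenzenesulfonyl chloride, Cc1ccc(cc1)S(Cl)(=O)=O
Why: Selective sulfonylation of a primary over a secondary alcohol: the C9 hydroxyl is unhindered, whereas the C7 hydroxyl is secondary, benzylic and next to the aryloxy-bearing C8, so a small excess of TsCl at 0 °C should give the monotosylate.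

Step 7
Reactants: 13 (2R,3R)-2-(4-allyl-2,6-dimethoxyphenoxy)-3-hydroxy-3-[3,4-dimethoxy-5-(triisopropylsilyloxy)phenyl]propyl 4-methylbenzenesulfonate
Product: 14 (1R,2R)-2-(4-allyl-2,6-dimethoxyphenoxy)-1-[3,4-dimethoxy-5-(triisopropylsilyloxy)phenyl]propan-1-ol
Conditions: LiBHEt3 (3 equiv), THF, 0 °C to rt; aq. NH4Cl
Reagents that add atoms: none
Why: SN2 displacement of a primary tosylate by hydride from LiBHEt3, a strongly nucleophilic hydride donor; the first equivalent converts the C7 hydroxyl into its alkoxide and a further equivalent cleaves the C9–O bond to leave the C9 methyl group, with no bond to C7 or C8 broken and the terminal alkene untouched.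

Step 8
Reactants: 14 (1R,2R)-2-(4-allyl-2,6-dimethoxyphenoxy)-1-[3,4-dimethoxy-5-(triisopropylsilyloxy)phenyl]propan-1-ol
Product: 15 (1R,2R)-2-(4-allyl-2,6-dimethoxyphenoxy)-1-(3-hydroxy-4,5-dimethoxyphenyl)propan-1-ol (CNP0144691.1)
Conditions: Bu4NF, THF, 0 °C; aq. NH4Cl
Reagents that add atoms: none
Why: Fluoride-induced cleavage of an aryl silyl ether, driven by the strength of the Si–F bond and the phenoxide leaving group; the conditions are not acidic, so the C7 alcohol should not ionise, and the phenol is meta to C7 and cannot expel the C7 oxygen as a quinone methide.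

## Compound list

1 | 4-allyl-2,6-dimethoxyphenol (methoxyeugenol) | C=CCc1cc(OC)c(O)c(OC)c1 | starting material
2 | bromoacetic acid | OC(=O)CBr | starting material
3 | (4-allyl-2,6-dimethoxyphenoxy)acetic acid | C=CCc1cc(OC)c(OCC(=O)O)c(OC)c1 | intermediate
4 | (S)-4-benzyloxazolidin-2-one | O=C1OC[C@H](Cc2ccccc2)N1 | starting material
5 | (4-allyl-2,6-dimethoxyphenoxy)acetic pivalic anhydride | C=CCc1cc(OC)c(OCC(=O)OC(=O)C(C)(C)C)c(OC)c1 | intermediate (not isolated)
6 | (S)-4-benzyl-3-[(4-allyl-2,6-dimethoxyphenoxy)acetyl]oxazolidin-2-one | C=CCc1cc(OC)c(OCC(=O)N2[C@@H](Cc3ccccc3)COC2=O)c(OC)c1 | intermediate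
7 | 3-hydroxy-4,5-dimethoxybenzaldehyde | COc1cc(C=O)cc(O)c1OC | starting material
8 | 4,5-dimethoxy-3-(triisopropylsilyloxy)benzaldehyde | O=Cc1cc(O[Si](C(C)C)(C(C)C)C(C)C)c(OC)c(OC)c1 | intermediate
9 | (S)-4-benzyl-3-[(Z)-2-(4-allyl-2,6-dimethoxyphenoxy)-1-(dibutylboryloxy)vinyl]oxazolidin-2-one (Z boron enolate of 6) | C=CCc1cc(OC)c(O/C=C(\OB(CCCC)CCCC)N2[C@@H](Cc3ccccc3)COC2=O)c(OC)c1 | intermediate (not isolated)
10 | O-dibutylboryl derivative of 11 at the C7 oxygen (boron aldolate, 2S,3R) | C=CCc1cc(OC)c(O[C@H](C(=O)N2[C@@H](Cc3ccccc3)COC2=O)[C@H](OB(CCCC)CCCC)c4cc(O[Si](C(C)C)(C(C)C)C(C)C)c(OC)c(OC)c4)c(OC)c1 | intermediate (not isolated)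
11 | (S)-4-benzyl-3-[(2S,3R)-2-(4-allyl-2,6-dimethoxyphenoxy)-3-hydroxy-3-[3,4-dimethoxy-5-(triisopropylsilyloxy)phenyl]propanoyl]oxazolidin-2-one | C=CCc1cc(OC)c(O[C@H](C(=O)N2[C@@H](Cc3ccccc3)COC2=O)[C@H](O)c4cc(O[Si](C(C)C)(C(C)C)C(C)C)c(OC)c(OC)c4)c(OC)c1 | intermediate
12 | (1R,2R)-2-(4-allyl-2,6-dimethoxyphenoxy)-1-[3,4-dimethoxy-5-(triisopropylsilyloxy)phenyl]propane-1,3-diol | C=CCc1cc(OC)c(O[C@H](CO)[C@H](O)c2cc(O[Si](C(C)C)(C(C)C)C(C)C)c(OC)c(OC)c2)c(OC)c1 | intermediate
13 | (2R,3R)-2-(4-allyl-2,6-dimethoxyphenoxy)-3-hydroxy-3-[3,4-dimethoxy-5-(triisopropylsilyloxy)phenyl]propyl 4-methylbenzenesulfonate | C=CCc1cc(OC)c(O[C@H](COS(=O)(=O)c2ccc(C)cc2)[C@H](O)c3cc(O[Si](C(C)C)(C(C)C)C(C)C)c(OC)c(OC)c3)c(OC)c1 | intermediate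
14 | (1R,2R)-2-(4-allyl-2,6-dimethoxyphenoxy)-1-[3,4-dimethoxy-5-(triisopropylsilyloxy)phenyl]propan-1-ol | C=CCc1cc(OC)c(O[C@H](C)[C@H](O)c2cc(O[Si](C(C)C)(C(C)C)C(C)C)c(OC)c(OC)c2)c(OC)c1 | intermediate
15 | (1R,2R)-2-(4-allyl-2,6-dimethoxyphenoxy)-1-(3-hydroxy-4,5-dimethoxyphenyl)propan-1-ol | C=CCc1cc(OC)c(O[C@H](C)[C@H](O)c2cc(O)c(OC)c(OC)c2)c(OC)c1 | target

## Step count and least certain steps

Total step count: 8. Longest linear sequence: 7 steps (steps 1, 2, 4, 5, 6, 7 and 8, from 1 to 15); step 3 prepares the aldehyde partner.

Step 4 (key step). The most likely failure is incomplete enolisation or loss of diastereoselection. The three ether oxygens around C8 (the aryloxy oxygen and the two ortho-methoxy groups) can bind the boron triflate, and the electron-rich aldehyde 8 is a sluggish electrophile. If the addition needs warming, retro-aldol equilibration towards the anti adduct and leakage to the other face become possible. Fallback: the route leaves from acid 3 and uses a titanium enolate with a different auxiliary. Acid 3 is coupled with (S)-4-benzylthiazolidine-2-thione (EDC·HCl, DMAP, CH2Cl2) to give (S)-4-benzyl-3-[(4-allyl-2,6-dimethoxyphenoxy)acetyl]thiazolidine-2-thione F1. Soft enolisation with TiCl4 (1 equiv), i-Pr2NEt and N-methylpyrrolidinone (1 equiv) in CH2Cl2 at 0 °C and addition of 8 should proceed through the non-chelated chair and give the syn adduct of the same sense, (S)-4-benzyl-3-[(2S,3R)-2-(4-allyl-2,6-dimethoxyphenoxy)-3-hydroxy-3-[3,4-dimethoxy-5-(triisopropylsilyloxy)phenyl]propanoyl]thiazolidine-2-thione F2. The thiazolidinethione is a better leaving group than the oxazolidinone, so NaBH4 in THF/EtOH should reduce F2 directly to diol 12, where the route is rejoined.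

Step 5. The most likely failure is retro-aldol fragmentation of the lithium aldolate, because the fragment released is a stabilised, electron-rich benzaldehyde. Hydride attack at the ring carbonyl of the auxiliary is the second risk, because the exocyclic carbonyl is crowded by the aryloxy group. Fallback: the route leaves from 11 and changes the order to hydrolysis, then reduction. LiOH/H2O2 in THF/H2O at 0 °C cleaves the exocyclic carbonyl selectively to (2S,3R)-2-(4-allyl-2,6-dimethoxyphenoxy)-3-hydroxy-3-[3,4-dimethoxy-5-(triisopropylsilyloxy)phenyl]propanoic acid F3. Me3SiCHN2 in MeOH/toluene gives methyl (2S,3R)-2-(4-allyl-2,6-dimethoxyphenoxy)-3-hydroxy-3-[3,4-dimethoxy-5-(triisopropylsilyloxy)phenyl]propanoate F4. The α-aryloxy ester F4 is reduced by LiBH4 in THF at 0 °C to diol 12, where the route is rejoined.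

Step 6. The most likely failure is over-sulfonylation. A sulfonate on the C7 oxygen would ionise readily because of the para-methoxy group, which would scramble C7 or lead to elimination, and long exposure of 13 to base could close an oxetane between the C7 oxygen and C9. Fallback: the route leaves from 12 and replaces the sulfonate by a halide made under neutral conditions. PPh3, I2 and imidazole in CH2Cl2 at 0 °C (Appel-type iodination, highly selective for primary hydroxyls because of the bulk of the phosphonium intermediate) give (1R,2S)-2-(4-allyl-2,6-dimethoxyphenoxy)-1-[3,4-dimethoxy-5-(triisopropylsilyloxy)phenyl]-3-iodopropan-1-ol F5. LiBHEt3 in THF reduces F5 to 14, where the route is rejoined.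

Step 7. The most likely failure is a competing reaction of the C7 alkoxide formed by the first equivalent of hydride: intramolecular displacement at C9 (oxetane formation, 4-exo-tet), or base-induced elimination across C8–C9. The β-aryloxy group slows the SN2 attack of hydride at C9, which gives these pathways more time. Fallback: the route leaves from 13 and masks the competing nucleophile. Et3SiOTf and 2,6-lutidine in CH2Cl2 at −78 °C give (2R,3R)-2-(4-allyl-2,6-dimethoxyphenoxy)-3-[3,4-dimethoxy-5-(triisopropylsilyloxy)phenyl]-3-(triethylsilyloxy)propyl 4-methylbenzenesulfonate F6. LiBHEt3 in THF then gives triethyl{(1R,2R)-2-(4-allyl-2,6-dimethoxyphenoxy)-1-[3,4-dimethoxy-5-(triisopropylsilyloxy)phenyl]propoxy}silane F7. Bu4NF in THF removes both silyl groups in one operation and returns to the route at 15, so the detour costs one step.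

## Further compounds

F1 | step 4 | (S)-4-benzyl-3-[(4-allyl-2,6-dimethoxyphenoxy)acetyl]thiazolidine-2-thione | C=CCc1cc(OC)c(OCC(=O)N2[C@@H](Cc3ccccc3)CSC2=S)c(OC)c1
F2 | step 4 | (S)-4-benzyl-3-[(2S,3R)-2-(4-allyl-2,6-dimethoxyphenoxy)-3-hydroxy-3-[3,4-dimethoxy-5-(triisopropylsilyloxy)phenyl]propanoyl]thiazolidine-2-thione | C=CCc1cc(OC)c(O[C@H](C(=O)N2[C@@H](Cc3ccccc3)CSC2=S)[C@H](O)c4cc(O[Si](C(C)C)(C(C)C)C(C)C)c(OC)c(OC)c4)c(OC)c1
F3 | step 5 | (2S,3R)-2-(4-allyl-2,6-dimethoxyphenoxy)-3-hydroxy-3-[3,4-dimethoxy-5-(triisopropylsilyloxy)phenyl]propanoic acid | C=CCc1cc(OC)c(O[C@H](C(=O)O)[C@H](O)c2cc(O[Si](C(C)C)(C(C)C)C(C)C)c(OC)c(OC)c2)c(OC)c1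
F4 | step 5 | methyl (2S,3R)-2-(4-allyl-2,6-dimethoxyphenoxy)-3-hydroxy-3-[3,4-dimethoxy-5-(triisopropylsilyloxy)phenyl]propanoate | C=CCc1cc(OC)c(O[C@H](C(=O)OC)[C@H](O)c2cc(O[Si](C(C)C)(C(C)C)C(C)C)c(OC)c(OC)c2)c(OC)c1
F5 | step 6 | (1R,2S)-2-(4-allyl-2,6-dimethoxyphenoxy)-1-[3,4-dimethoxy-5-(triisopropylsilyloxy)phenyl]-3-iodopropan-1-ol | C=CCc1cc(OC)c(O[C@H](CI)[C@H](O)c2cc(O[Si](C(C)C)(C(C)C)C(C)C)c(OC)c(OC)c2)c(OC)c1
F6 | step 7 | (2R,3R)-2-(4-allyl-2,6-dimethoxyphenoxy)-3-[3,4-dimethoxy-5-(triisopropylsilyloxy)phenyl]-3-(triethylsilyloxy)propyl 4-methylbenzenesulfonate | C=CCc1cc(OC)c(O[C@H](COS(=O)(=O)c2ccc(C)cc2)[C@H](O[Si](CC)(CC)CC)c3cc(O[Si](C(C)C)(C(C)C)C(C)C)c(OC)c(OC)c3)c(OC)c1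
F7 | step 7 | triethyl{(1R,2R)-2-(4-allyl-2,6-dimethoxyphenoxy)-1-[3,4-dimethoxy-5-(triisopropylsilyloxy)phenyl]propoxy}silane | C=CCc1cc(OC)c(O[C@H](C)[C@H](O[Si](CC)(CC)CC)c2cc(O[Si](C(C)C)(C(C)C)C(C)C)c(OC)c(OC)c2)c(OC)c1
A1 | alternative 1 | 5-bromo-2-({(1E)-1-[3,4-dimethoxy-5-(triisopropylsilyloxy)phenyl]prop-1-en-2-yl}oxy)-1,3-dimethoxybenzene | COc1cc(Br)cc(OC)c1O/C(C)=C/c1cc(O[Si](C(C)C)(C(C)C)C(C)C)c(OC)c(OC)c1
A2 | alternative 1 | (1R,2R)-2-(4-bromo-2,6-dimethoxyphenoxy)-1-[3,4-dimethoxy-5-(triisopropylsilyloxy)phenyl]propan-1-ol | COc1cc(Br)cc(OC)c1O[C@H](C)[C@H](O)c1cc(O[Si](C(C)C)(C(C)C)C(C)C)c(OC)c(OC)c1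
A3 | alternative 2 | (1R,2R)-1-(tert-butyldimethylsilyloxy)-1-[3,4-dimethoxy-5-(triisopropylsilyloxy)phenyl]propan-2-ol | O[C@H](C)[C@H](O[Si](C)(C)C(C)(C)C)c1cc(O[Si](C(C)C)(C(C)C)C(C)C)c(OC)c(OC)c1
A4 | alternative 2 | 5-allyl-2-bromo-1,3-dimethoxybenzene | C=CCc1cc(OC)c(Br)c(OC)c1
A5 | alternative 2 | tert-butyl{(1R,2R)-2-(4-allyl-2,6-dimethoxyphenoxy)-1-[3,4-dimethoxy-5-(triisopropylsilyloxy)phenyl]propoxy}dimethylsilane | C=CCc1cc(OC)c(O[C@H](C)[C@H](O[Si](C)(C)C(C)(C)C)c2cc(O[Si](C(C)C)(C(C)C)C(C)C)c(OC)c(OC)c2)c(OC)c1
A6 | alternative 3 | (R)-2-(4-allyl-2,6-dimethoxyphenoxy)propanal | C=CCc1cc(OC)c(O[C@H](C)C=O)c(OC)c1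
A7 | alternative 3 | [3,4-dimethoxy-5-(triisopropylsilyloxy)phenyl]magnesium bromide | COc1cc([Mg]Br)cc(O[Si](C(C)C)(C(C)C)C(C)C)c1OC
A8 | alternative 3 | (1R,2R)-2-(4-allyl-2,6-dimethoxyphenoxy)-1-[3,4-dimethoxy-5-(triisopropylsilyloxy)phenyl]propan-1-ol (identical with 14) | C=CCc1cc(OC)c(O[C@H](C)[C@H](O)c2cc(O[Si](C(C)C)(C(C)C)C(C)C)c(OC)c(OC)c2)c(OC)c1
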